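**Retrosynthetic overview**
1. The target comes from selective C2 de-acetylation of a diacetate. Ring C is closed last by a bromonium-initiated cation–π cyclisation of a 2-(4-methylpent-3-enyl)allyl acetate side chain. The tertiary C1' cation is caught by the neighbouring acetate (C2'–C3' bond; sets C1' and C4').
2. The C1–C8 bond comes from a syn-aldol of a regiodefined trans-hydrindan-2-one enolate with 6-methyl-2-methylidenehept-5-enal, followed in the same flask by chelate-controlled 1,3-syn reduction (sets C1, C8, C2).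
3. Five-membered ring B comes from Wacker oxidation and aldol condensation of an allyl ketone. The C7 carbinol comes from a vinylogous Rubottom oxidation, and the trans ring fusion from 1,4-hydrosilylation.
4. Key step: the quaternary C3a and the neopentylic C4–Br are made together by a bromonium-triggered 1,2-allyl shift (semipinacol) of (S)-1-allyl-2-methylcyclohex-2-enol. That alcohol comes from catalytic asymmetric allylation of 2-methylcyclohex-2-enone.
5. Ring order: ring A (bought as the enone), then ring B, then ring C.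

Locants and assumption: hydrindane C1–C7a follow indene numbering; C8 is the acetoxy methine; C1'–C6' is the cyclohexane (C1' carbinol, C3' CMe2, C4' CHBr). Compounds 4–6 are carried as C6/C7 methyl epimers, because that centre is planarised in step 6.

**Step 1**
Reactants: 1 2-methylcyclohex-2-en-1-one
Product: 2 (S)-2-methyl-1-(prop-2-en-1-yl)cyclohex-2-en-1-ol
Conditions: Ti(OiPr)4 (20 mol%), BINOL (20 mol%, antipode giving the S carbinol), iPrOH (20 equiv), Sn(CH2CH=CH2)4 (1.2 equiv), CH2Cl2, rt
Reagents that add atoms: tetraallylstannane, C=CC[Sn](CC=C)(CC=C)CC=C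
Why: Catalytic asymmetric 1,2-allylation of a ketone, in which the BINOLate–titanium Lewis acid tells the sp2 (methyl-bearing) flank of the cyclic enone from the sp3 flank, gives only carbonyl addition and sets the carbinol centre as S.

**Step 2**
Reactants: 2 (S)-2-methyl-1-(prop-2-en-1-yl)cyclohex-2-en-1-ol
Product: 3 (2S,3S)-3-bromo-2-methyl-2-(prop-2-en-1-yl)cyclohexan-1-one
Conditions: NBS (1.05 equiv), CH2Cl2/HFIP 4:1, −40 °C, dark
Reagents that add atoms: N-bromosuccinimide, O=C1CCC(=O)N1Br
Why: Proposed new method: NBS activated by hydrogen bonding to HFIP transfers Br+ reversibly to the electron-rich trisubstituted ring alkene (the monosubstituted allyl alkene is far less nucleophilic); only the bromiranium ion on the face opposite the pseudo-axial allyl group has a C–C bond antiperiplanar to the breaking C2–Br bond, so allyl shifts suprafacially from C1 to the tertiary terminus C2 while the hydroxyl oxygen becomes the ketone, which makes the step irreversible, builds the quaternary centre and the adjacent C–Br in an anti sense (allyl trans, methyl cis to Br) and passes the carbinol chirality to both new centres, whereas the other bromiranium ion can only close reversibly to a protonated epoxide and drains back; the closest known reaction type is the halonium-induced semipinacol rearrangement of allylic alcohols, shown so far for aryl or ring-carbon migration from exocyclic carbinols and strained cycloalkanols, not for an open-chain alkene-bearing sp3 group leaving an endocyclic tertiary carbinol with chirality transfer.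

**Step 3**
Reactants: 3 (2S,3S)-3-bromo-2-methyl-2-(prop-2-en-1-yl)cyclohexan-1-one
Product: 4 (2S,3S)-3-bromo-2,6-dimethyl-2-(prop-2-en-1-yl)cyclohexan-1-one (C6 epimers)
Conditions: LiN(iPr)2 (1.1 equiv), THF, −78 °C; MeI (3 equiv), −78 → −30 °C
Reagents that add atoms: iodomethane, CI
Why: Enolate alkylation that is regiospecific because only C6 carries α-hydrogens; the non-nucleophilic base cannot add to the carbonyl, and the new centre is planarised later so its configuration does not matter.

**Step 4**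
Reactants: 4 (2S,3S)-3-bromo-2,6-dimethyl-2-(prop-2-en-1-yl)cyclohexan-1-one
Product: 5 (2S,3S)-3-bromo-2,6-dimethyl-2-(2-oxopropyl)cyclohexan-1-one (C6 epimers)
Conditions: PdCl2 (10 mol%), CuCl (1 equiv), O2 (1 atm), DMF/H2O 7:1, rt
Reagents that add atoms: water, O
Why: Wacker–Tsuji oxidation, in which Markovnikov hydroxypalladation of the terminal alkene gives the methyl ketone while the ketone and the hindered secondary bromide are inert.

**Step 5**
Reactants: 5 (2S,3S)-3-bromo-2,6-dimethyl-2-(2-oxopropyl)cyclohexan-1-one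
Product: 6 (3aS,4S)-4-bromo-3a,7-dimethyl-3,3a,4,5,6,7-hexahydro-2H-inden-2-one (C7 epimers)
Conditions: p-TsOH·H2O (20 mol%), PhMe, reflux, Dean–Stark
Reagents that add atoms: none
Why: Acid-catalysed intramolecular aldol condensation of a 1,4-diketone closes ring B; the quaternary carbon blocks furan formation, the bridged aldol alternative cannot dehydrate and reverts, and acid avoids the C7a alkoxide that under base could fragment (Grob) against the antiperiplanar C4–Br.

**Step 6**
Reactants: 6 (3aS,4S)-4-bromo-3a,7-dimethyl-3,3a,4,5,6,7-hexahydro-2H-inden-2-one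
Product: 8 (3aS,4S,7R)-4-bromo-7-hydroxy-3a,7-dimethyl-3,3a,4,5,6,7-hexahydro-2H-inden-2-one, via trimethylsilyl dienol ether 7 (not isolated)
Conditions: TMSOTf (1.5 equiv), Et3N (3 equiv), CH2Cl2, 0 °C → rt; then mCPBA (1.1 equiv), NaHCO3, −20 °C; aq. citric acid work-up
Reagents that add atoms: mCPBA, O=C(OO)c1cccc(Cl)c1; trimethylsilyl triflate, C[Si](C)(C)OS(=O)(=O)C(F)(F)F (its silyl group stays only in 7)
Why: Vinylogous Rubottom oxidation, in which equilibrating silylation gives the extended heteroannular dienol ether and the peracid attacks C7 axially, syn to the angular methyl as steroidal 3,5-dienol ethers do at C6, giving the axial 7-OH and equatorial 7-methyl (7R).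

**Step 7**
Reactants: 8 (3aS,4S,7R)-4-bromo-7-hydroxy-3a,7-dimethyl-3,3a,4,5,6,7-hexahydro-2H-inden-2-one
Product: 9 (3aS,4S,7R,7aS)-4-bromo-3a,7-dimethyl-2-(triethylsilyloxy)-3a,4,5,6,7,7a-hexahydro-3H-inden-7-ol
Conditions: RhCl(PPh3)3 (2 mol%), Et3SiH (1.5 equiv), PhMe, 60 °C
Reagents that add atoms: triethylsilane, CC[SiH](CC)CC
Why: Rhodium-catalysed 1,4-hydrosilylation of the enone binds the face opposite the angular methyl and the axial 7-OH, so hydride reaches C7a from below (trans fusion, 7aS) and the enol ether is fixed regiospecifically toward C1.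

**Step 8**
Reactants: 10 5-bromo-2-methylpent-2-ene; 11 prop-2-yn-1-ol
Product: 13 6-methyl-2-methylidenehept-5-en-1-ol, via homoprenylmagnesium bromide 12 (not isolated)
Conditions: Mg, THF, 35 °C; then 11 (0.4 equiv), CuI (10 mol%), THF/Et2O, 0 °C → rt; aq. NH4Cl
Reagents that add atoms: magnesium, [Mg] (stays only in 12)
Why: Copper-catalysed, alkoxide-directed carbomagnesiation of propargyl alcohol places the alkyl group on the internal alkyne carbon and gives the 2-substituted allylic alcohol after protonolysis.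

**Step 9**
Reactants: 13 6-methyl-2-methylidenehept-5-en-1-ol
Product: 14 6-methyl-2-methylidenehept-5-enal
Conditions: MnO2 (10 equiv), CH2Cl2, rt
Reagents that add atoms: none
Why: Chemoselective MnO2 oxidation of an allylic alcohol to the 2-alkylacrolein without touching either alkene.

**Step 10**
Reactants: 9 (3aS,4S,7R,7aS)-4-bromo-3a,7-dimethyl-2-(triethylsilyloxy)-3a,4,5,6,7,7a-hexahydro-3H-inden-7-ol; 14 6-methyl-2-methylidenehept-5-enal
Product: 16 (1S,2R,3aS,4S,7R,7aS)-4-bromo-1-[(1R)-1-hydroxy-6-methyl-2-methylidenehept-5-en-1-yl]-3a,7-dimethyloctahydro-1H-indene-2,7-diol, via titanium aldolate 15 (not isolated)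
Conditions: MeLi (2.1 equiv), THF, 0 °C; ClTi(OiPr)3 (2.2 equiv), −78 °C; 14 (1.3 equiv), −78 °C; then LiBH4 (3 equiv), −78 → −40 °C; aq. NH4F
Reagents that add atoms: chlorotitanium triisopropoxide, CC(C)O[Ti](Cl)(OC(C)C)OC(C)C (its Ti(OiPr)3 units stay only in 15)
Why: Aldol addition of a triisopropoxytitanium enolate of a cyclic ketone is syn-selective; it takes place on the ring-B face trans to C7 (sets C1 and C8), and the titanium chelate between the C8 alkoxide and the C2 ketone shields that same face, so borohydride attacks from the opposite side in a Narasaka–Prasad-type 1,3-syn reduction (2R).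

**Step 11**
Reactants: 16 (1S,2R,3aS,4S,7R,7aS)-4-bromo-1-[(1R)-1-hydroxy-6-methyl-2-methylidenehept-5-en-1-yl]-3a,7-dimethyloctahydro-1H-indene-2,7-diol
Product: 17 (1R)-1-[(1S,2R,3aS,4S,7R,7aS)-2-acetoxy-4-bromo-7-hydroxy-3a,7-dimethyloctahydro-1H-inden-1-yl]-6-methyl-2-methylidenehept-5-en-1-yl acetate
Conditions: Ac2O (4 equiv), pyridine, DMAP (10 mol%), CH2Cl2, 0 °C → rt
Reagents that add atoms: acetic anhydride, CC(=O)OC(C)=O
Why: DMAP-catalysed acylation esterifies both secondary alcohols while the axial tertiary 7-OH, syn-diaxial to the angular methyl, stays free.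

**Step 12**
Reactants: 17 (1R)-1-[(1S,2R,3aS,4S,7R,7aS)-2-acetoxy-4-bromo-7-hydroxy-3a,7-dimethyloctahydro-1H-inden-1-yl]-6-methyl-2-methylidenehept-5-en-1-yl acetate
Product: 19 (R)-[(1S,2R,3aS,4S,7R,7aS)-2-acetoxy-4-bromo-7-hydroxy-3a,7-dimethyloctahydro-1H-inden-1-yl][(1R,4S)-4-bromo-1-hydroxy-3,3-dimethylcyclohexyl]methyl acetate, via spiro acetoxonium ion 18 (not isolated)
Conditions: Et2SBr·SbCl5Br (1.1 equiv), MeNO2, −25 °C, 10 min; then aq. NaHCO3/Na2SO3, rt
Reagents that add atoms: bromodiethylsulfonium bromopentachloroantimonate, CC[S+](Br)CC.Cl[Sb-](Cl)(Cl)(Cl)(Cl)Br; water, O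
Why: Bromonium-initiated cation–π cyclisation through a chair puts Br equatorial and the bulky C8 group equatorial; the C8 acetate carbonyl captures the C1' cation axially (neighbouring-group participation) with the hydrindanyl group turned to the unhindered C6' side, which gives 1'R,4'S, and hydrolysis followed by acyl equilibration leaves the acetate on the secondary oxygen.

**Step 13**
Reactants: 19 (R)-[(1S,2R,3aS,4S,7R,7aS)-2-acetoxy-4-bromo-7-hydroxy-3a,7-dimethyloctahydro-1H-inden-1-yl][(1R,4S)-4-bromo-1-hydroxy-3,3-dimethylcyclohexyl]methyl acetate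
Product: 20 (R)-[(1R,4S)-4-bromo-1-hydroxy-3,3-dimethylcyclohexyl][(1S,2R,3aS,4S,7R,7aS)-4-bromo-2,7-dihydroxy-3a,7-dimethyloctahydro-1H-inden-1-yl]methyl acetate (CNP0166243.1)
Conditions: K2CO3 (0.2 equiv), MeOH, −10 °C, stopped at mono-cleavage
Reagents that add atoms: none
Why: Sterically differentiated transesterification, in which the cyclopentyl C2 acetate is methanolysed faster than the C8 acetate, which is now flanked by a fully substituted C1' and the branched C1.

**Compound list**
1 | 2-methylcyclohex-2-en-1-one | CC1=CCCCC1=O | starting material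
2 | (S)-2-methyl-1-(prop-2-en-1-yl)cyclohex-2-en-1-ol | O[C@@]1(CC=C)C(C)=CCCC1 | intermediate
3 | (2S,3S)-3-bromo-2-methyl-2-(prop-2-en-1-yl)cyclohexan-1-one | C=CC[C@]1(C)[C@@H](Br)CCCC1=O | intermediate
4 | (2S,3S)-3-bromo-2,6-dimethyl-2-(prop-2-en-1-yl)cyclohexan-1-one (C6 epimers) | C=CC[C@]1(C)[C@@H](Br)CCC(C)C1=O | intermediate
5 | (2S,3S)-3-bromo-2,6-dimethyl-2-(2-oxopropyl)cyclohexan-1-one (C6 epimers) | CC(=O)C[C@]1(C)[C@@H](Br)CCC(C)C1=O | intermediate
6 | (3aS,4S)-4-bromo-3a,7-dimethyl-3,3a,4,5,6,7-hexahydro-2H-inden-2-one (C7 epimers) | O=C1C[C@]2(C)[C@@H](Br)CCC(C)C2=C1 | intermediate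
7 | (3aS,4S)-4-bromo-3a,7-dimethyl-2-(trimethylsilyloxy)-3a,4,5,6-tetrahydro-3H-indene (extended dienol ether) | C[Si](C)(C)OC=1C[C@]2(C)[C@@H](Br)CCC(C)=C2C=1 | intermediate
8 | (3aS,4S,7R)-4-bromo-7-hydroxy-3a,7-dimethyl-3,3a,4,5,6,7-hexahydro-2H-inden-2-one | O=C1C[C@]2(C)[C@@H](Br)CC[C@@](C)(O)C2=C1 | intermediate
9 | (3aS,4S,7R,7aS)-4-bromo-3a,7-dimethyl-2-(triethylsilyloxy)-3a,4,5,6,7,7a-hexahydro-3H-inden-7-ol | C1=C(O[Si](CC)(CC)CC)C[C@]2(C)[C@@H](Br)CC[C@@](C)(O)[C@@H]12 | intermediate
10 | 5-bromo-2-methylpent-2-ene | CC(C)=CCCBr | starting material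
11 | prop-2-yn-1-ol | C#CCO | starting material
12 | (4-methylpent-3-en-1-yl)magnesium bromide | CC(C)=CCC[Mg]Br | intermediate
13 | 6-methyl-2-methylidenehept-5-en-1-ol | CC(C)=CCCC(=C)CO | intermediate
14 | 6-methyl-2-methylidenehept-5-enal | CC(C)=CCCC(=C)C=O | intermediate
15 | bis(triisopropoxytitanium) alkoxide of (1R,3aS,4S,7R,7aS)-4-bromo-7-hydroxy-1-[(1R)-1-hydroxy-6-methyl-2-methylidenehept-5-en-1-yl]-3a,7-dimethyloctahydro-2H-inden-2-one | CC(C)O[Ti](OC(C)C)(OC(C)C)O[C@H]([C@@H]1C(=O)C[C@]2(C)[C@@H](Br)CC[C@@](C)(O[Ti](OC(C)C)(OC(C)C)OC(C)C)[C@@H]12)C(=C)CCC=C(C)C | intermediate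
16 | (1S,2R,3aS,4S,7R,7aS)-4-bromo-1-[(1R)-1-hydroxy-6-methyl-2-methylidenehept-5-en-1-yl]-3a,7-dimethyloctahydro-1H-indene-2,7-diol | O[C@H]([C@@H]1[C@H](O)C[C@]2(C)[C@@H](Br)CC[C@@](C)(O)[C@@H]12)C(=C)CCC=C(C)C | intermediate
17 | (1R)-1-[(1S,2R,3aS,4S,7R,7aS)-2-acetoxy-4-bromo-7-hydroxy-3a,7-dimethyloctahydro-1H-inden-1-yl]-6-methyl-2-methylidenehept-5-en-1-yl acetate | CC(=O)O[C@H]([C@@H]1[C@H](OC(C)=O)C[C@]2(C)[C@@H](Br)CC[C@@](C)(O)[C@@H]12)C(=C)CCC=C(C)C | intermediate
18 | spiro 2-methyl-1,3-dioxolan-2-ylium ion bridging O–C8 and O–C1' (ring C closed, 4'S bromide), bromopentachloroantimonate salt | C[C+]1O[C@H]([C@@H]3[C@H](OC(C)=O)C[C@]4(C)[C@@H](Br)CC[C@@](C)(O)[C@@H]34)[C@@]2(O1)CC[C@H](Br)C(C)(C)C2.Cl[Sb-](Cl)(Cl)(Cl)(Cl)Br | intermediate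
19 | (R)-[(1S,2R,3aS,4S,7R,7aS)-2-acetoxy-4-bromo-7-hydroxy-3a,7-dimethyloctahydro-1H-inden-1-yl][(1R,4S)-4-bromo-1-hydroxy-3,3-dimethylcyclohexyl]methyl acetate | CC(=O)O[C@H]([C@@H]1[C@H](OC(C)=O)C[C@]2(C)[C@@H](Br)CC[C@@](C)(O)[C@@H]12)[C@@]1(O)CC[C@H](Br)C(C)(C)C1 | intermediate
20 | (R)-[(1R,4S)-4-bromo-1-hydroxy-3,3-dimethylcyclohexyl][(1S,2R,3aS,4S,7R,7aS)-4-bromo-2,7-dihydroxy-3a,7-dimethyloctahydro-1H-inden-1-yl]methyl acetate | CC(=O)O[C@H]([C@@H]1[C@H](O)C[C@]2(C)[C@@H](Br)CC[C@@](C)(O)[C@@H]12)[C@@]1(O)CC[C@H](Br)C(C)(C)C1 | target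

**Totals**
Total step count: 13. Longest linear sequence: 11 (steps 1–7 and 10–13).

**Three steps most likely to fail**

*Step 2 (the proposed new step).* The risks are bromination of the allyl alkene, epoxide or ether formation, and ionisation of the tertiary allylic alcohol. The fallback uses only known reaction types, keeps the 1,2-allyl shift, sets out from 1 and comes back at 3.
- The titanium/BINOL allylation with the mirror-image ligand gives the (R)-carbinol F1. It is epoxidised in the same flask with tBuOOH under hydroxyl direction to the epoxy alcohol F2.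
- BF3·OEt2 opens the epoxide at the tertiary carbon with the antiperiplanar allyl shift (the established semipinacol of 2,3-epoxy alcohols) and gives the hydroxy ketone F3.
- TBSOTf/2,6-lutidine gives the silyl ether F4. (PhO)3P/Br2/Et3N then turns the ketone into the alkenyl bromide F5.
- Hydrogen-atom-transfer hydrogenation with Co(acac)2, tBuOOH, Et3SiH and 1,4-cyclohexadiene prefers the bromoalkene to the monosubstituted alkene. It delivers hydrogen anti to the axial methyl and gives the bromide F6.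
- Bu4NF gives the bromo alcohol F7, and Dess–Martin oxidation gives 3.
- The former carbinol carbon ends up as the ketone, which is why the mirror-image ligand is used.

*Step 12.* The risks are weak diastereocontrol from C8 over the remote bromonium face, and proton loss from the C1' cation. The fallback fixes the bromonium face by reagent control, sets out from 17 and comes back at 19 through 18.
- Shi epoxidation uses the fructose-derived ketone antipode that gives the R epoxide, with KHSO5 (as 2KHSO5·KHSO4·K2SO4) and K2CO3 buffer. It oxidises only the trisubstituted alkene and gives the epoxide F8.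
- Li2NiBr4 in THF opens the epoxide at the secondary carbon with inversion and gives the bromohydrin F9.
- Ionisation of the tertiary alcohol in HFIP with catalytic TfOH regenerates a single bromiranium ion by bromine participation. That ion cyclises to 18 and is hydrolysed to 19.

*Step 13.* The risks are over-cleavage and 1,3-acyl migration once the 2-OH is free. The fallback replaces kinetic ester differentiation by an orthogonal protecting group, sets out from 16 and comes back at 20.
- TBSCl/imidazole silylates the less hindered ring alcohol and gives the C2 silyl ether F10.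
- Ac2O/DMAP gives the C8 acetate F11.
- Et2SBr·SbCl5Br in MeNO2, then aqueous NaHCO3, closes ring C and gives the silyl-protected bromide F12.
- HF·pyridine then releases 20.

**Further compounds**
F1 | step 2 | (R)-2-methyl-1-(prop-2-en-1-yl)cyclohex-2-en-1-ol | O[C@]1(CC=C)C(C)=CCCC1
F2 | step 2 | (1R,2R,6R)-1-methyl-2-(prop-2-en-1-yl)-7-oxabicyclo[4.1.0]heptan-2-ol | O[C@]1(CC=C)[C@]2(C)O[C@@H]2CCC1
F3 | step 2 | (2S,3R)-3-hydroxy-2-methyl-2-(prop-2-en-1-yl)cyclohexan-1-one | C=CC[C@]1(C)C(=O)CCC[C@H]1O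
F4 | step 2 | (2S,3R)-3-(tert-butyldimethylsilyloxy)-2-methyl-2-(prop-2-en-1-yl)cyclohexan-1-one | C=CC[C@]1(C)C(=O)CCC[C@H]1O[Si](C)(C)C(C)(C)C
F5 | step 2 | [(1R,2S)-3-bromo-2-methyl-2-(prop-2-en-1-yl)cyclohex-3-en-1-yl]oxy(tert-butyl)dimethylsilane | C=CC[C@]1(C)C(Br)=CCC[C@H]1O[Si](C)(C)C(C)(C)C
F6 | step 2 | [(1R,2S,3S)-3-bromo-2-methyl-2-(prop-2-en-1-yl)cyclohexyl]oxy(tert-butyl)dimethylsilane | C=CC[C@]1(C)[C@@H](Br)CCC[C@H]1O[Si](C)(C)C(C)(C)C
F7 | step 2 | (1R,2S,3S)-3-bromo-2-methyl-2-(prop-2-en-1-yl)cyclohexan-1-ol | C=CC[C@]1(C)[C@@H](Br)CCC[C@H]1O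
F8 | step 12 | diacetate 17 with the trisubstituted alkene as its (R)-epoxide (3,3-dimethyloxiran-2-yl terminus) | CC(=O)O[C@H]([C@@H]1[C@H](OC(C)=O)C[C@]2(C)[C@@H](Br)CC[C@@](C)(O)[C@@H]12)C(=C)CC[C@H]1OC1(C)C
F9 | step 12 | diacetate 17 with the trisubstituted alkene as its (S)-5-bromo-6-hydroxy-6-methyl bromohydrin | CC(=O)O[C@H]([C@@H]1[C@H](OC(C)=O)C[C@]2(C)[C@@H](Br)CC[C@@](C)(O)[C@@H]12)C(=C)CC[C@H](Br)C(C)(C)O
F10 | step 13 | 2-O-tert-butyldimethylsilyl ether of triol 16 | O[C@H]([C@@H]1[C@H](O[Si](C)(C)C(C)(C)C)C[C@]2(C)[C@@H](Br)CC[C@@](C)(O)[C@@H]12)C(=C)CCC=C(C)C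
F11 | step 13 | 8-O-acetyl-2-O-tert-butyldimethylsilyl derivative of triol 16 | CC(=O)O[C@H]([C@@H]1[C@H](O[Si](C)(C)C(C)(C)C)C[C@]2(C)[C@@H](Br)CC[C@@](C)(O)[C@@H]12)C(=C)CCC=C(C)C
F12 | step 13 | 2-O-tert-butyldimethylsilyl ether of target 20 | CC(=O)O[C@H]([C@@H]1[C@H](O[Si](C)(C)C(C)(C)C)C[C@]2(C)[C@@H](Br)CC[C@@](C)(O)[C@@H]12)[C@@]1(O)CC[C@H](Br)C(C)(C)C1
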